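**Strategy.** The pyranone ring (ring C) is opened at O1–C2 and C4–C4a, which leads back to an aryl ester: the isoferuloyl three-carbon unit sits on the oxygen that becomes O1 of a 4-geranyl-3,5-bis(MOM-oxy)phenol. In one flask, a photo-Fries shift moves the acyl group from O1 to the ortho carbon (C4–C4a), and the phenol so freed closes onto C2 under a cinchona thiourea that sets C2 as S. The step exploits the mirror symmetry of ring A through C8a and C6: both carbons ortho to O1 are equivalent, the para carbon C6 is blocked by geranyl, and O1 is the only free hydroxyl, so only the 6-geranyl flavanone can form.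

Key step: step 7

Conventions: flavanone numbering (O1, C2, C3, C4, C4a, C5–C8, C8a); ring A is the benzo ring, ring B the 2-aryl group, ring C the pyranone. MOM = methoxymethyl; geranyl = (2E)-3,7-dimethylocta-2,6-dien-1-yl.

Assumption: the quinidine-derived bifunctional thiourea is taken to give the (2S) ring closure. The sense of induction is to be confirmed on a small scale; if it is reversed, the pseudoenantiomeric quinine-derived thiourea takes its place.

**Step 1**
Reactants: 1 isovanillin (3-hydroxy-4-methoxybenzaldehyde)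
Product: 2 4-methoxy-3-(methoxymethoxy)benzaldehyde
Conditions: MOMCl, i-Pr2NEt, CH2Cl2, 0 °C → rt
Reagents that add atoms: chloromethyl methyl ether (MOMCl), COCCl
Why: Williamson-type O-alkylation of the phenol with the reactive α-chloro ether should proceed cleanly, the aldehyde being inert to these conditions.

**Step 2**
Reactants: 2 4-methoxy-3-(methoxymethoxy)benzaldehyde
Product: 3 (2E)-3-[4-methoxy-3-(methoxymethoxy)phenyl]prop-2-enoic acid
Conditions: malonic acid, pyridine, piperidine (cat.), 90 °C; cold citric acid work-up (pH 4)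
Reagents that add atoms: malonic acid, OC(=O)CC(=O)O
Why: Knoevenagel–Doebner condensation with decarboxylation in hot pyridine should give the E-cinnamic acid, and the MOM acetal is stable to the basic medium and the buffered work-up.

**Step 3**
Reactants: 4 resorcinol
Product: 5 1,3-bis(methoxymethoxy)benzene
Conditions: NaH, DMF, 0 °C; MOMCl, 0 °C → rt
Reagents that add atoms: chloromethyl methyl ether (MOMCl), COCCl
Why: Double Williamson-type O-alkylation of the resorcinol dianion is a standard protection.

**Step 4**
Reactants: 5 1,3-bis(methoxymethoxy)benzene; 6 geranyl bromide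
Product: 8 2-geranyl-1,3-bis(methoxymethoxy)benzene, via aryllithium 7 (not isolated)
Conditions: n-BuLi, THF, 0 °C; CuBr·SMe2 (10 mol %), geranyl bromide, −78 °C → rt
Reagents that add atoms: none
Why: Directed ortho-metalation places lithium on the carbon between the two cooperating MOM groups, and copper-catalysed SN2 allylation with the primary allylic bromide should keep the E geometry of the geranyl chain.

**Step 5**
Reactants: 8 2-geranyl-1,3-bis(methoxymethoxy)benzene
Product: 10 4-geranyl-3,5-bis(methoxymethoxy)phenol, via arylboronate 9 (not isolated)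
Conditions: [Ir(OMe)(cod)]2 (1.5 mol %), 4,4'-di-tert-butyl-2,2'-bipyridine (3 mol %), B2pin2 (0.55 equiv), THF, 50 °C; then NaBO3·4H2O, THF/H2O, rt
Reagents that add atoms: sodium perborate, [Na+].[Na+].O[B-]1(O)OO[B-](O)(O)OO1 (oxygen of the new hydroxyl); bis(pinacolato)diboron, CC1(C)OB(OC1(C)C)B1OC(C)(C)C(C)(C)O1 (boryl group of intermediate 9 only)
Why: Sterically governed iridium-catalysed aromatic C–H borylation should take place at the only ring C–H without an ortho substituent (para to geranyl), and perborate oxidation of the C–B bond gives the phenol without touching the trisubstituted alkenes.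

**Step 6**
Reactants: 10 4-geranyl-3,5-bis(methoxymethoxy)phenol; 3 (2E)-3-[4-methoxy-3-(methoxymethoxy)phenyl]prop-2-enoic acid
Product: 11 4-geranyl-3,5-bis(methoxymethoxy)phenyl (2E)-3-[4-methoxy-3-(methoxymethoxy)phenyl]prop-2-enoate
Conditions: DCC, DMAP (10 mol %), CH2Cl2, 0 °C → rt
Reagents that add atoms: none
Why: Steglich esterification of the unhindered phenol under neutral conditions should preserve the E-alkene and all three MOM groups.

**Step 7**
Reactants: 11 4-geranyl-3,5-bis(methoxymethoxy)phenyl (2E)-3-[4-methoxy-3-(methoxymethoxy)phenyl]prop-2-enoate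
Product: 13 (2S)-6-geranyl-5,7-bis(methoxymethoxy)-2-[4-methoxy-3-(methoxymethoxy)phenyl]-2,3-dihydro-4H-chromen-4-one, via chalcone 12 (not isolated)
Conditions: hν (300 nm), degassed PhMe (10 mM), 20 °C; then lamp off, concentrated to 0.1 M, N-[3,5-bis(trifluoromethyl)phenyl]-N'-[(9R)-6'-methoxycinchonan-9-yl]thiourea (10 mol %), 0 °C; silica filtration
Reagents that add atoms: none
Why: Excitation of the aryl ester cleaves the O1–acyl bond homolytically, the caged phenoxyl/cinnamoyl radical pair recombines at an ortho carbon and the dienone tautomerises to the 2'-hydroxychalcone 12 (C4–C4a bond); with the lamp off, the thiourea binds the enone carbonyl while its quinuclidine nitrogen activates the freed phenol, which adds to the β-carbon (O1–C2 bond). The closest known reaction types are the photo-Fries rearrangement of aryl cinnamates to 2'-hydroxychalcones and the cinchona-thiourea-catalysed oxa-Michael cyclisation of 2'-hydroxychalcones to flavanones, here run one after the other in the same flask. Ring C closes by 6-endo-trig attack of O1 on the enone. The new stereocenter C2 is set by the chiral catalyst, which holds phenol and enone in one hydrogen-bonded array and leaves one face of the β-carbon open. The site of the acyl shift is secured because the two carbons ortho to O1 are equivalent by symmetry and the para carbon carries geranyl; the 6-geranyl rather than 8-geranyl regiochemistry is secured because O1 is the only free hydroxyl, the other ortho oxygen being a MOM ether. The step is an isomerisation with no by-product, and the closure is run cold in the dark and ended by silica filtration so that reversible ring opening should not erode the configuration at C2.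

**Step 8**
Reactants: 13 (2S)-6-geranyl-5,7-bis(methoxymethoxy)-2-[4-methoxy-3-(methoxymethoxy)phenyl]-2,3-dihydro-4H-chromen-4-one
Product: 14 (2S)-6-geranyl-5,7-dihydroxy-2-(3-hydroxy-4-methoxyphenyl)-2,3-dihydro-4H-chromen-4-one
Conditions: HCl (3 M aq.)/MeOH, 45 °C, short reaction time
Reagents that add atoms: none
Why: Acid-catalysed methanolysis of the three MOM acetals should free the phenols; C2 is not enolisable and ring opening of flavanones is base-promoted, so the configuration should hold, and brief exposure to dilute acid is chosen to spare the geranyl alkenes.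

**Compound list**
1 | isovanillin (3-hydroxy-4-methoxybenzaldehyde) | COc1ccc(C=O)cc1O | starting material
2 | 4-methoxy-3-(methoxymethoxy)benzaldehyde | COc1ccc(C=O)cc1OCOC | intermediate
3 | (2E)-3-[4-methoxy-3-(methoxymethoxy)phenyl]prop-2-enoic acid | COc1ccc(/C=C/C(=O)O)cc1OCOC | intermediate
4 | resorcinol | Oc1cccc(O)c1 | starting material
5 | 1,3-bis(methoxymethoxy)benzene | COCOc1cccc(OCOC)c1 | intermediate
6 | geranyl bromide, (2E)-1-bromo-3,7-dimethylocta-2,6-diene | BrC/C=C(\C)CCC=C(C)C | starting material
7 | [2,6-bis(methoxymethoxy)phenyl]lithium | [Li]c1c(OCOC)cccc1OCOC | intermediate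
8 | 2-[(2E)-3,7-dimethylocta-2,6-dien-1-yl]-1,3-bis(methoxymethoxy)benzene | COCOc1cccc(OCOC)c1C/C=C(\C)CCC=C(C)C | intermediate
9 | 2-{4-[(2E)-3,7-dimethylocta-2,6-dien-1-yl]-3,5-bis(methoxymethoxy)phenyl}-4,4,5,5-tetramethyl-1,3,2-dioxaborolane | COCOc1cc(B2OC(C)(C)C(C)(C)O2)cc(OCOC)c1C/C=C(\C)CCC=C(C)C | intermediate
10 | 4-[(2E)-3,7-dimethylocta-2,6-dien-1-yl]-3,5-bis(methoxymethoxy)phenol | COCOc1cc(O)cc(OCOC)c1C/C=C(\C)CCC=C(C)C | intermediate
11 | 4-[(2E)-3,7-dimethylocta-2,6-dien-1-yl]-3,5-bis(methoxymethoxy)phenyl (2E)-3-[4-methoxy-3-(methoxymethoxy)phenyl]prop-2-enoate | COc1ccc(/C=C/C(=O)Oc2cc(OCOC)c(C/C=C(\C)CCC=C(C)C)c(OCOC)c2)cc1OCOC | intermediate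
12 | (2E)-1-{3-[(2E)-3,7-dimethylocta-2,6-dien-1-yl]-6-hydroxy-2,4-bis(methoxymethoxy)phenyl}-3-[4-methoxy-3-(methoxymethoxy)phenyl]prop-2-en-1-one | COc1ccc(/C=C/C(=O)c2c(O)cc(OCOC)c(C/C=C(\C)CCC=C(C)C)c2OCOC)cc1OCOC | intermediate
13 | (2S)-6-[(2E)-3,7-dimethylocta-2,6-dien-1-yl]-5,7-bis(methoxymethoxy)-2-[4-methoxy-3-(methoxymethoxy)phenyl]-2,3-dihydro-4H-chromen-4-one | COc1ccc([C@@H]2CC(=O)c3c(cc(OCOC)c(C/C=C(\C)CCC=C(C)C)c3OCOC)O2)cc1OCOC | intermediate
14 | (2S)-6-[(2E)-3,7-dimethylocta-2,6-dien-1-yl]-5,7-dihydroxy-2-(3-hydroxy-4-methoxyphenyl)-2,3-dihydro-4H-chromen-4-one (6-geranylhesperetin) | COc1ccc([C@@H]2CC(=O)c3c(cc(O)c(C/C=C(\C)CCC=C(C)C)c3O)O2)cc1O | target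

**Total step count:** 8 steps.
**Longest linear sequence:** 6 steps (steps 3 to 8, from resorcinol 4).

**Steps most likely to fail**

1. Step 7. In the irradiation stage the radical pair may escape the solvent cage, and the cinnamoyl chromophore may divert light into E/Z isomerisation or [2+2] dimerisation. The chalcone may also close under light without the catalyst, giving a racemic background. In the catalysed stage, facial selectivity may be poor or the closure may reverse. The fallback sets out from 10 and comes back at 13. Phenol 10 is acetylated (Ac2O, pyridine) to 4-geranyl-3,5-bis(methoxymethoxy)phenyl acetate F1. A photo-Fries shift of this simple acetyl group (254 nm, cyclohexane), free of alkene photochemistry, gives 1-[3-geranyl-6-hydroxy-2,4-bis(methoxymethoxy)phenyl]ethan-1-one F2. Claisen–Schmidt condensation of F2 with aldehyde 2 (KOH, EtOH, rt) builds chalcone 12, now isolated. NaOAc in refluxing EtOH closes it to the racemic flavanone F3. Preparative HPLC on a chiral stationary phase (amylose tris(3,5-dimethylphenylcarbamate)) then delivers 13, and the (2R) enantiomer is returned to the NaOAc equilibration.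

2. Step 5. Iridium boryl hydride species may hydroborate, isomerise or borylate the allylic positions of the geranyl alkenes, and the electron-rich phenol may be over-oxidised. The fallback sets out from 5 and comes back at 10, with the C–H borylation done before any alkene is present. Under the same iridium catalyst, 5 is borylated at the only position free of ortho substituents to give 2-[3,5-bis(methoxymethoxy)phenyl]-4,4,5,5-tetramethyl-1,3,2-dioxaborolane F4. NaBO3 oxidation gives 3,5-bis(methoxymethoxy)phenol F5, which is masked (TIPSCl, imidazole, DMF) as [3,5-bis(methoxymethoxy)phenoxy]triisopropylsilane F6. Lithiation between the MOM groups (n-BuLi, THF, 0 °C) gives {2,6-bis(methoxymethoxy)-4-[(triisopropylsilyl)oxy]phenyl}lithium F7. Allylation with 6 (CuBr·SMe2 cat.) gives [4-geranyl-3,5-bis(methoxymethoxy)phenoxy]triisopropylsilane F8, and TBAF (THF, 0 °C) releases 10.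

3. Step 8. The acid may cyclise the geranyl chain onto the flanking C5 or C7 hydroxyl (chroman formation), add methanol or HCl across the trisubstituted alkenes, or slowly open ring C at C2. The fallback sets out from 13 and comes back at 14 by an aprotic cleavage. TMSOTf and 2,2'-bipyridyl (CH2Cl2, 0 °C) should convert each aryl MOM ether into the aryl silyl ether, giving the tris(trimethylsilyl) ether of the target F9. Water at neutral pH then hydrolyses F9 to 14.

**Further compounds**
F1 | step 7 | 4-geranyl-3,5-bis(methoxymethoxy)phenyl acetate | CC(=O)Oc1cc(OCOC)c(C/C=C(\C)CCC=C(C)C)c(OCOC)c1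
F2 | step 7 | 1-[3-geranyl-6-hydroxy-2,4-bis(methoxymethoxy)phenyl]ethan-1-one | CC(=O)c1c(O)cc(OCOC)c(C/C=C(\C)CCC=C(C)C)c1OCOC
F3 | step 7 | racemic 6-geranyl-5,7-bis(methoxymethoxy)-2-[4-methoxy-3-(methoxymethoxy)phenyl]-2,3-dihydro-4H-chromen-4-one | COc1ccc(C2CC(=O)c3c(cc(OCOC)c(C/C=C(\C)CCC=C(C)C)c3OCOC)O2)cc1OCOC
F4 | step 5 | 2-[3,5-bis(methoxymethoxy)phenyl]-4,4,5,5-tetramethyl-1,3,2-dioxaborolane | COCOc1cc(OCOC)cc(B2OC(C)(C)C(C)(C)O2)c1
F5 | step 5 | 3,5-bis(methoxymethoxy)phenol | COCOc1cc(O)cc(OCOC)c1
F6 | step 5 | [3,5-bis(methoxymethoxy)phenoxy]triisopropylsilane | COCOc1cc(O[Si](C(C)C)(C(C)C)C(C)C)cc(OCOC)c1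
F7 | step 5 | {2,6-bis(methoxymethoxy)-4-[(triisopropylsilyl)oxy]phenyl}lithium | [Li]c1c(OCOC)cc(O[Si](C(C)C)(C(C)C)C(C)C)cc1OCOC
F8 | step 5 | [4-geranyl-3,5-bis(methoxymethoxy)phenoxy]triisopropylsilane | COCOc1cc(O[Si](C(C)C)(C(C)C)C(C)C)cc(OCOC)c1C/C=C(\C)CCC=C(C)C
F9 | step 8 | (2S)-6-geranyl-2-{4-methoxy-3-[(trimethylsilyl)oxy]phenyl}-5,7-bis[(trimethylsilyl)oxy]-2,3-dihydro-4H-chromen-4-one | COc1ccc([C@@H]2CC(=O)c3c(cc(O[Si](C)(C)C)c(C/C=C(\C)CCC=C(C)C)c3O[Si](C)(C)C)O2)cc1O[Si](C)(C)C
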